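The vessel was a closed, stirred flask holding a racemic substrate, a partner and a single-handed catalyst, and I wanted to know which temperature history leaves the most left-handed product.

all flasks: free catalyst 0.60 mM

| flask | left-handed substrate | right-handed substrate | partner | temperature | remark | time |
|---|---|---|---|---|---|---|
| maple | 0.15 M | 0.15 M | 0.24 M | −5 °C | run made earlier |  |
| cedar | 0.22 M | 0.22 M | 0.24 M | 15 °C | run made earlier |  |
| winter | 0.30 M | 0.30 M | 0.240 M | 0 °C |  | 10 h |
| spring | 0.30 M | 0.30 M | 0.240 M |  | at 30 °C until 5.0 h, from then on at 0 °C | 10 h |
| summer | 0.30 M | 0.30 M | 0.240 M | 30 °C |  | 10 h |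

| run | time / h | left-handed product / % | left-handed substrate / % |
|---|---|---|---|
| maple | 1.00 | 1.1 | 47.5 |
| maple | 3.00 | 6.6 | 42.5 |
| maple | 6.00 | 11.6 | 37.6 |
| maple | 8.00 | 15.6 | 33.6 |
| maple | 12.0 | 20.9 | 30.1 |
| cedar | 1.33 | 10.3 | 37.5 |
| cedar | 2.50 | 16.7 | 33.7 |
| cedar | 4.00 | 20.6 | 29.7 |
| cedar | 5.00 | 19.6 | 30.6 |
| cedar | 6.00 | 21.2 | 28.8 |

(scatter of a reading: 1 percentage point)

- the flask with the highest amount of left-handed product, in percent of the left-handed substrate and right-handed substrate together charged ("all alike" if they lie within 1.5 percentage points) (winter / spring / summer / all alike)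
- final left-handed product, as a percentage of the left-handed substrate and right-handed substrate together charged, in winter
- final left-handed product, as a percentage of the left-handed substrate and right-handed substrate together charged, in spring
- final left-handed product, as a percentage of the left-handed substrate and right-handed substrate together charged, in summer

- free catalyst is single-handed; left-handed substrate and right-handed substrate are mirror images of each other, charged as a racemate, each of them at the stated concentration
- what was read earlier has a scatter of 1 percentage point, one standard deviation
- steps thought possible: free catalyst + left-handed substrate <-> catalyst intermediate A; free catalyst + right-handed substrate <-> catalyst intermediate B; partner + catalyst intermediate A -> free catalyst + left-handed product; partner + catalyst intermediate B -> free catalyst + right-handed product; partner -> decomposed reagent; 2 free catalyst <-> resting dimer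

Cedar levelled off near 21.2% of left-handed product with 28.8% of left-handed substrate still present, so I took partner as the limiting reagent and treated its loss as pseudo-first-order. Cedar's last reading, taken as the plateau, gave 38.9% as the partner's share, the part of the charged partner that ends as left-handed product. Maple's slowing rate gave a partner time constant of 18.1 h and a projected share of 55.4%, while cedar's first reading gave 2.00 h.

I ran straight lines in temperature through the logarithms of the time constant and of the share's odds. At 30 °C they gave 0.383 h and a share of 27.8%, so summer should reach 11.1%. Spring is cooled at 5.0 h, far later than that time constant, so I gave it the same figure. At 0 °C the lines gave 10.4 h and a share of 51.2%, so winter should reach 12.6% in 10 h. I put winter ahead of summer, though only by about the margin.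

The forecast said all alike, with 14%, 13% and 13%: “The differences lie inside 1.5 points”. On the ranking it differed from my reckoning.

The flask gave winter: 15.0% in winter, 10.7% in spring and 10.7% in summer.

    free catalyst + left-handed substrate ⇌ catalyst intermediate A (K = 24.0 M⁻¹, k = 7300 M⁻¹ h⁻¹, Ea = 37.0 kJ mol⁻¹, ΔH = 7.00 kJ mol⁻¹)
    free catalyst + right-handed substrate ⇌ catalyst intermediate B (K = 2.80 M⁻¹, k = 18000 M⁻¹ h⁻¹, Ea = 46.0 kJ mol⁻¹, ΔH = 6.00 kJ mol⁻¹)
    partner + catalyst intermediate A → free catalyst + left-handed product (k = 130 M⁻¹ h⁻¹, Ea = 57.0 kJ mol⁻¹)
    partner + catalyst intermediate B → free catalyst + right-handed product (k = 47.0 M⁻¹ h⁻¹, Ea = 48.0 kJ mol⁻¹)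
    partner → decomposed reagent (k = 0.0330 h⁻¹, Ea = 94.0 kJ mol⁻¹)
    2 free catalyst ⇌ resting dimer, settled at all times (K = 700 M⁻¹, ΔH = −37.0 kJ mol⁻¹)
    (constants at 0 °C)

Summer's product was a partner share of 26.6%, below cedar's. For a repeat of winter at −15 °C, the same lines gave 4.25%, and that flask gave 4.88%. Summer had come to rest: partner stood at 0% after 10.0 h, and its product still stood at 10.7% after 100 h, ten times that time; spring's stood at 10.7% after 100 h. Winter had not: with 39% of its partner left, 100 h carries its product from 15.0% to 24.3%, a share of 60.7%, with partner down to 0.0135%.

(Readings and results stem from a simulated flask for an exercise, and the scatter is random.)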